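**Retrosynthetic overview**

1. Numbering: spiro carbon C6; ring B = C1H2–C2HBr–C3(Cl)(CH3)–C4H2–C5H2; ring A = C7(=C14H2)–C8H2–C9H(OH)–C10HBr–C11(CH3)2. The strategy rests on one feature. The methylidene carbon C7 is a masked ketone that sits directly on C6, and C6 is bonded to quaternary C11. The congested C6–C11 bond can therefore be read as the trace of a pinacol-type shift of C11 from C7 to a cationic C6.
2. Late stage, on the finished skeleton: the cis C9-OH/C10-Br pair comes from a C9=C10 alkene (trans bromohydrin, oxidation, hydride reduction). C14 comes from titanium methylenation of the C7 ketone. C2-Br comes from an equatorial C2-OH by SN2 inversion.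
3. Key disconnection: C1–C2 and C6–C11 are cut together. This opens ring B and contracts ring A to a 1-alkenyl-2,2-dimethylcyclopent-3-enol silyl ether tethered to an α-chloro-α-methyl aldehyde.
4. C3 is the only stereocentre the precursor needs. It comes from Sharpless epoxidation of an E-trisubstituted allylic alcohol, chloride opening at C3 with inversion, and glycol cleavage. The C6–C7 bond comes from a vinylcerium addition to 2,2-dimethylcyclopent-3-enone.
5. Ring order: the five-membered carbocycle comes with the dione. Ring B is closed and ring A is enlarged from five to six members in one operation.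

Key step: step 12

Remark: the carbinol carbon C7 is formed without control and is erased in the key step. Both C7 configurations are carried on together and the SMILES leave C7 open. All locants follow the numbering above, which is also the spiro[5.5]undecane numbering used in the names.

**Step 1**
Reactants: 1 2,2-dimethylcyclopentane-1,3-dione
Product: 3 5,5-dimethyl-4-oxocyclopent-1-en-1-yl trifluoromethanesulfonate, via potassium enolate 2 (not isolated)
Conditions: KHMDS (1.05 equiv), THF, −78 °C; PhNTf2, −78 → 0 °C
Reagents that add atoms: N-phenylbis(trifluoromethanesulfonimide), O=S(=O)(N(c1ccccc1)S(=O)(=O)C(F)(F)F)C(F)(F)F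
Why: Enol triflate formation: the quaternary carbon leaves only the ring CH2 groups for deprotonation and the two carbonyls are equivalent, so a single enolate forms and is O-sulfonylated to one mono-triflate.

**Step 2**
Reactants: 3 5,5-dimethyl-4-oxocyclopent-1-en-1-yl trifluoromethanesulfonate
Product: 4 2,2-dimethylcyclopent-3-en-1-one
Conditions: Pd(PPh3)4 (3 mol %), LiCl (3 equiv), Bu3SnH (1.1 equiv), THF, 25–50 °C; distillation
Reagents that add atoms: none
Why: Palladium-catalysed tin hydride reduction of a vinyl triflate runs under neutral conditions, which should keep the β,γ double bond from moving into conjugation as an amine/formate medium might allow.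

**Step 3**
Reactants: 5 trimethyl(prop-1-yn-1-yl)silane; 6 2,3-dibromoprop-1-ene
Product: 8 (5-bromohex-5-en-1-yn-1-yl)trimethylsilane, via propargyllithium 7 (not isolated)
Conditions: n-BuLi, THF, −78 → −20 °C; 6, −78 °C → rt
Reagents that add atoms: none
Why: Alkylation of a silyl-blocked propargyllithium: only the allylic bromide of 6 is displaced (SN2 and SN2' give the same product) while the vinylic bromide, the later C6 handle, is inert.

**Step 4**
Reactants: 8 (5-bromohex-5-en-1-yn-1-yl)trimethylsilane
Product: 9 2-bromohex-1-en-5-yne
Conditions: K2CO3 (cat.), MeOH, rt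
Reagents that add atoms: none
Why: Methoxide-induced protodesilylation of an alkynylsilane frees the terminal alkyne without touching the vinyl bromide.

**Step 5**
Reactants: 9 2-bromohex-1-en-5-yne
Product: 12 (2E)-6-bromo-3-methylhepta-2,6-dien-1-ol, via alkenylalane 10 (not isolated), via lithium alanate 11 (not isolated)
Conditions: Me3Al, Cp2ZrCl2 (20 mol %), CH2Cl2, 0 °C → rt; hexane/THF, n-BuLi (1 equiv per Al), −78 → 0 °C; (CH2O)n, rt
Reagents that add atoms: trimethylaluminium, C[Al](C)C; paraformaldehyde (as formaldehyde), C=O
Why: Negishi zirconium-catalysed carboalumination adds methyl and aluminium syn with aluminium on the terminal carbon, and hydroxymethylation of the alanate proceeds with retention, so the C2=C3 alkene should be the pure E isomer on which the later enantiomeric purity at C3 depends.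

**Step 6**
Reactants: 12 (2E)-6-bromo-3-methylhepta-2,6-dien-1-ol; 4 2,2-dimethylcyclopent-3-en-1-one
Product: 15 1-[(5E)-7-hydroxy-5-methylhepta-1,5-dien-2-yl]-2,2-dimethylcyclopent-3-en-1-ol (racemic), via dilithio species 13 (not isolated), via organocerium reagent 14 (not isolated)
Conditions: n-BuLi (1.0 equiv) then t-BuLi (2.1 equiv), Et2O, −78 °C; anhydrous CeCl3 (2.2 equiv), THF, −78 °C; 4 (1.2 equiv), −78 °C; aq NH4Cl
Reagents that add atoms: none
Why: Bromine–lithium exchange followed by an Imamoto organocerium 1,2-addition: the weakly basic cerium reagent should add to the hindered carbonyl of 4 rather than remove its doubly activated (α-keto and allylic) C8 protons, forming the C6–C7 bond with a racemic C7 that is of no consequence.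

**Step 7**
Reactants: 15 1-[(5E)-7-hydroxy-5-methylhepta-1,5-dien-2-yl]-2,2-dimethylcyclopent-3-en-1-ol
Product: 16 bis(triethylsilyl) ether of 15
Conditions: TESOTf (2.5 equiv), 2,6-lutidine (3.5 equiv), CH2Cl2, −78 → 0 °C
Reagents that add atoms: triethylsilyl trifluoromethanesulfonate, CC[Si](CC)(CC)OS(=O)(=O)C(F)(F)F
Why: Silyl ether formation with a silyl triflate, which is reactive enough for the tertiary carbinol flanked by C11, while the hindered base keeps acid away from the ionisable allylic C7–O bond.

**Step 8**
Reactants: 16 bis(triethylsilyl) ether of 15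
Product: 17 (2E)-6-[2,2-dimethyl-1-(triethylsilyloxy)cyclopent-3-en-1-yl]-3-methylhepta-2,6-dien-1-ol
Conditions: PPTS (10 mol %), MeOH/CH2Cl2, −10 → 0 °C
Reagents that add atoms: none
Why: Selective solvolysis of a silyl ether: the primary allylic TES ether is methanolysed much faster than the tertiary one buried between C6 and C11.

**Step 9**
Reactants: 17 (2E)-6-[2,2-dimethyl-1-(triethylsilyloxy)cyclopent-3-en-1-yl]-3-methylhepta-2,6-dien-1-ol
Product: 18 {(2R,3R)-3-{3-[2,2-dimethyl-1-(triethylsilyloxy)cyclopent-3-en-1-yl]but-3-en-1-yl}-3-methyloxiran-2-yl}methanol (C7 epimer pair)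
Conditions: Ti(OiPr)4 (10 mol %), D-(−)-DIPT (12 mol %), TBHP (decane), 4 Å MS, CH2Cl2, −20 °C
Reagents that add atoms: tert-butyl hydroperoxide, CC(C)(C)OO
Why: Katsuki–Sharpless asymmetric epoxidation: only the alkene that carries a free allylic hydroxyl binds to titanium, and the D-(−)-tartrate delivers oxygen to the face of the E alkene that gives the (2R,3R) epoxide, which avoids relying on enamine catalysis to tell a methyl from a CH2 group at a fully substituted α-carbon.

**Step 10**
Reactants: 18 the (2R,3R)-epoxy alcohol
Product: 19 (2R,3S)-3-chloro-6-[2,2-dimethyl-1-(triethylsilyloxy)cyclopent-3-en-1-yl]-3-methylhept-6-ene-1,2-diol (C7 epimer pair)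
Conditions: Cl2Ti(OiPr)2 (1.5 equiv), CH2Cl2, −20 → 0 °C; aq NaHCO3/Rochelle salt
Reagents that add atoms: dichlorotitanium diisopropoxide, CC(C)O[Ti](Cl)(Cl)OC(C)C
Why: Titanium-assisted regioselective opening of a 2,3-epoxy alcohol: the chelated epoxy alkoxide is attacked by chloride at tertiary C3, the carbon better able to carry charge, from the rear of the C–O bond, so inversion sets C3 as S.

**Step 11**
Reactants: 19 the (2R,3S)-chloro diol
Product: 20 (2S)-2-chloro-5-[2,2-dimethyl-1-(triethylsilyloxy)cyclopent-3-en-1-yl]-2-methylhex-5-enal (C3 = S in route numbering; C7 epimer pair)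
Conditions: NaIO4 on silica gel, CH2Cl2, rt
Reagents that add atoms: none
Why: Malaprade glycol cleavage removes the hydroxymethyl carbon and turns C2 into the aldehyde under near-neutral conditions, and the fully substituted C3 cannot epimerise.

**Step 12**
Reactants: 20 (2S)-2-chloro-5-[2,2-dimethyl-1-(triethylsilyloxy)cyclopent-3-en-1-yl]-2-methylhex-5-enal
Product: 23 (2R,3S,6S)-3-chloro-2-hydroxy-3,11,11-trimethylspiro[5.5]undec-9-en-7-one, via C6 cation 21 (not isolated), via tin alkoxide 22 (not isolated)
Conditions: SnCl4 (1.1 equiv), 2,6-di-tert-butyl-4-methylpyridine (0.3 equiv), CH2Cl2 (0.01 M), −78 → −40 °C; aq NaHCO3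
Reagents that add atoms: none
Why: Proposed new method: SnCl4 binds the aldehyde oxygen, the methylene terminus C1 of the 1,1-disubstituted alkene attacks C2, and the charge that builds at C6 (21) is discharged at once by the 1,2-shift of C11 from C7 to C6, after which the silyloxycarbenium ion gives up Et3SiCl and leaves the C7 ketone as tin alkoxide 22; the closest known reaction type is the Prins–pinacol cascade of acetal-tethered 1-alkenylcycloalkanol silyl ethers with ring enlargement, which has not been shown with the tether on the internal alkene carbon (spiro outcome) or with an α-chloro aldehyde as initiator. Ring B closes 6-endo-trig at the alkene (exo at the carbonyl), the only mode that places the charge on tertiary C6, whereas ring A is not closed at all but grows from the cyclopentene by the C7-to-C6 shift. C6 is controlled by the C3 stereocentre through a chair in which the C3 methyl is equatorial and the smaller chlorine axial: C11, the bulkiest group on C7, stands perpendicular to the alkene plane on the face away from the aldehyde and is delivered antiperiplanar to the new C1–C2 bond, that is equatorially and cis to chlorine, while C7 becomes axial. C2 is controlled by the same chair, the tin-bound oxygen taking the equatorial site because an axial one would run into C7 as it swings axial, which places the C2 hydroxyl cis to chlorine. The step needs C11 and not C8 to migrate; both are allylic, so the choice rests on the higher substitution of C11 and on its alignment with the empty orbital. It also needs the aldehyde to react before C7–O or C3–Cl ionise and before C5 loses a proton: low temperature and the hindered pyridine keep acid away, a cation at C3 beside the complexed carbonyl is disfavoured, C7 carries no hydrogen for a concerted ene path, and the shift is intramolecular and ends in a C=O bond.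

**Step 13**
Reactants: 23 (2R,3S,6S)-3-chloro-2-hydroxy-3,11,11-trimethylspiro[5.5]undec-9-en-7-one
Product: 24 (2S,3S,6S)-2-bromo-3-chloro-3,11,11-trimethylspiro[5.5]undec-9-en-7-one
Conditions: CBr4, P(n-Oct)3, toluene, 70 °C
Reagents that add atoms: carbon tetrabromide, BrC(Br)(Br)Br
Why: Appel-type bromination: the equatorial alkoxyphosphonium group is displaced by bromide along the axial line (SN2, inversion) to give the bromide trans to chlorine, while the cis chlorine cannot participate and the equatorial leaving group has no antiperiplanar hydrogen, so retention and E2 are disfavoured.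

**Step 14**
Reactants: 24 (2S,3S,6S)-2-bromo-3-chloro-3,11,11-trimethylspiro[5.5]undec-9-en-7-one
Product: 25 (2S,3S,6S,9R,10R)-2,10-dibromo-3-chloro-9-hydroxy-3,11,11-trimethylspiro[5.5]undecan-7-one
Conditions: NBS (1.1 equiv), acetone/H2O, 0 °C
Reagents that add atoms: N-bromosuccinimide, O=C1CCC(=O)N1Br; water, O
Why: Bromohydrin formation: with the axial C2 bromine in place the C7 carbonyl should turn toward C5, which puts C1 axial on ring A, so the bromonium ion forms on the face of C1 (opposite the pseudoaxial C11 methyl) and is opened trans-diaxially by water at C9, the end remote from quaternary C11, setting C10 as R with bromine cis to C1 and leaving a C9 hydroxyl that is still trans.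

**Step 15**
Reactants: 25 (2S,3S,6S,9R,10R)-2,10-dibromo-3-chloro-9-hydroxy-3,11,11-trimethylspiro[5.5]undecan-7-one
Product: 26 9-O-triethylsilyl ether of 25
Conditions: TESOTf (1.2 equiv), 2,6-lutidine, CH2Cl2, −78 → 0 °C
Reagents that add atoms: triethylsilyl trifluoromethanesulfonate, CC[Si](CC)(CC)OS(=O)(=O)C(F)(F)F
Why: Silyl ether protection under weakly basic conditions masks the hydroxyl, which as a metal alkoxide in the next step would close onto C10 to an epoxide.

**Step 16**
Reactants: 26 9-O-triethylsilyl ether of 25
Product: 27 triethyl{[(2S,3S,6R,9R,10R)-2,10-dibromo-3-chloro-3,11,11-trimethyl-7-methylidenespiro[5.5]undecan-9-yl]oxy}silane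
Conditions: Tebbe reagent (3 equiv, toluene), pyridine (cat.), THF, −40 °C → rt; Na2SO4·10H2O
Reagents that add atoms: Tebbe reagent, C[Al-]1(C)C[Ti]([Cl+]1)(C1C=CC=C1)C1C=CC=C1
Why: Tebbe methylenation ([2+2] addition of titanocene methylidene and cycloreversion) is non-basic, so the β-silyloxy ketone is neither enolised nor eliminated as an ylide would risk, zinc-based variants that would strip the vicinal Br/Cl pair are avoided, and alkyl halides are inert to the carbene.

**Step 17**
Reactants: 27 the 7-methylidene silyl ether
Product: 28 (2S,3S,6R,9R,10R)-2,10-dibromo-3-chloro-3,11,11-trimethyl-7-methylidenespiro[5.5]undecan-9-ol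
Conditions: HF·pyridine, pyridine, THF, 0 °C → rt
Reagents that add atoms: none
Why: Fluoride-mediated desilylation in a buffered acidic medium never produces a free alkoxide, so the trans bromohydrin does not close to the epoxide and the exocyclic alkene stays in place.

**Step 18**
Reactants: 28 (2S,3S,6R,9R,10R)-2,10-dibromo-3-chloro-3,11,11-trimethyl-7-methylidenespiro[5.5]undecan-9-ol
Product: 29 (2S,3S,6R,10R)-2,10-dibromo-3-chloro-3,11,11-trimethyl-7-methylidenespiro[5.5]undecan-9-one
Conditions: Dess–Martin periodinane, NaHCO3, CH2Cl2, 0 °C; used at once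
Reagents that add atoms: none
Why: Dess–Martin oxidation is neutral when buffered, so the enolisable C10 bromide should keep its configuration and the C7 methylidene should not slip into conjugation through the doubly activated C8.

**Step 19**
Reactants: 29 (2S,3S,6R,10R)-2,10-dibromo-3-chloro-3,11,11-trimethyl-7-methylidenespiro[5.5]undecan-9-one
Product: 30 (2S,3S,6R,9S,10R)-2,10-dibromo-3-chloro-3,11,11-trimethyl-7-methylidenespiro[5.5]undecan-9-ol (target CNP0247242.3)
Conditions: DIBAL-H (1.5 equiv), Et2O, −78 °C; Rochelle salt
Reagents that add atoms: none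
Why: Diastereoselective aluminium hydride reduction of an α-bromo ketone: hydride should reach C9 from the face opposite the C10 bromine (polar Felkin–Anh alignment), so oxygen ends cis to bromine and C9 is set as S, while the low temperature leaves the halides and the skipped enone untouched.

**Compound list**

1 | 2,2-dimethylcyclopentane-1,3-dione | CC1(C)C(=O)CCC1=O | starting material
2 | potassium enolate of 1 | CC1(C)C(=O)CC=C1[O-].[K+] | intermediate
3 | 5,5-dimethyl-4-oxocyclopent-1-en-1-yl trifluoromethanesulfonate | CC1(C)C(=O)CC=C1OS(=O)(=O)C(F)(F)F | intermediate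
4 | 2,2-dimethylcyclopent-3-en-1-one | O=C1CC=CC1(C)C | intermediate
5 | trimethyl(prop-1-yn-1-yl)silane | CC#C[Si](C)(C)C | starting material
6 | 2,3-dibromoprop-1-ene | C=C(Br)CBr | starting material
7 | [3-(trimethylsilyl)prop-2-yn-1-yl]lithium | [Li]CC#C[Si](C)(C)C | intermediate
8 | (5-bromohex-5-en-1-yn-1-yl)trimethylsilane | C=C(Br)CCC#C[Si](C)(C)C | intermediate
9 | 2-bromohex-1-en-5-yne | C=C(Br)CCC#C | intermediate
10 | [(1E)-5-bromo-2-methylhexa-1,5-dien-1-yl]dimethylalane | C[Al](C)/C=C(\C)CCC(Br)=C | intermediate
11 | lithium butyl[(1E)-5-bromo-2-methylhexa-1,5-dien-1-yl]dimethylalanate | [Li+].CCCC[Al-](C)(C)/C=C(\C)CCC(Br)=C | intermediate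
12 | (2E)-6-bromo-3-methylhepta-2,6-dien-1-ol | OC/C=C(\C)CCC(Br)=C | intermediate
13 | lithium (2E)-6-lithio-3-methylhepta-2,6-dien-1-olate | [Li]OC/C=C(\C)CCC([Li])=C | intermediate
14 | dichlorocerium reagent from 13 | [Li]OC/C=C(\C)CCC(=C)[Ce](Cl)Cl | intermediate
15 | 1-[(5E)-7-hydroxy-5-methylhepta-1,5-dien-2-yl]-2,2-dimethylcyclopent-3-en-1-ol (racemic) | OC/C=C(\C)CCC(=C)C1(O)CC=CC1(C)C | intermediate
16 | bis(triethylsilyl) ether of 15 | CC[Si](CC)(CC)OC/C=C(\C)CCC(=C)C1(O[Si](CC)(CC)CC)CC=CC1(C)C | intermediate
17 | (2E)-6-[2,2-dimethyl-1-(triethylsilyloxy)cyclopent-3-en-1-yl]-3-methylhepta-2,6-dien-1-ol | OC/C=C(\C)CCC(=C)C1(O[Si](CC)(CC)CC)CC=CC1(C)C | intermediate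
18 | (2R,3R)-epoxy alcohol from 17 (C7 epimer pair) | OC[C@H]1O[C@]1(C)CCC(=C)C1(O[Si](CC)(CC)CC)CC=CC1(C)C | intermediate
19 | (2R,3S)-3-chloro-1,2-diol from 18 (C7 epimer pair) | OC[C@@H](O)[C@@](C)(Cl)CCC(=C)C1(O[Si](CC)(CC)CC)CC=CC1(C)C | intermediate
20 | (2S)-2-chloro-5-[2,2-dimethyl-1-(triethylsilyloxy)cyclopent-3-en-1-yl]-2-methylhex-5-enal (key-step precursor, C7 epimer pair) | O=C[C@@](C)(Cl)CCC(=C)C1(O[Si](CC)(CC)CC)CC=CC1(C)C | intermediate
21 | ring B closed, tertiary C6 cation with tin-bound C2 oxygen | Cl[Sn-](Cl)(Cl)(Cl)O[C@@H]1C[C+](CC[C@]1(C)Cl)C1(O[Si](CC)(CC)CC)CC=CC1(C)C | intermediate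
22 | trichlorotin alkoxide of 23 | O=C1CC=CC(C)(C)[C@@]12CC[C@](C)(Cl)[C@H](O[Sn](Cl)(Cl)Cl)C2 | intermediate
23 | (2R,3S,6S)-3-chloro-2-hydroxy-3,11,11-trimethylspiro[5.5]undec-9-en-7-one (key-step product) | O=C1CC=CC(C)(C)[C@@]12CC[C@](C)(Cl)[C@H](O)C2 | intermediate
24 | (2S,3S,6S)-2-bromo-3-chloro-3,11,11-trimethylspiro[5.5]undec-9-en-7-one | O=C1CC=CC(C)(C)[C@@]12CC[C@](C)(Cl)[C@@H](Br)C2 | intermediate
25 | (2S,3S,6S,9R,10R)-2,10-dibromo-3-chloro-9-hydroxy-3,11,11-trimethylspiro[5.5]undecan-7-one | O=C1C[C@@H](O)[C@H](Br)C(C)(C)[C@@]12CC[C@](C)(Cl)[C@@H](Br)C2 | intermediate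
26 | 9-O-triethylsilyl ether of 25 | O=C1C[C@@H](O[Si](CC)(CC)CC)[C@H](Br)C(C)(C)[C@@]12CC[C@](C)(Cl)[C@@H](Br)C2 | intermediate
27 | 7-methylidene compound from 26, (2S,3S,6R,9R,10R) | C=C1C[C@@H](O[Si](CC)(CC)CC)[C@H](Br)C(C)(C)[C@@]12CC[C@](C)(Cl)[C@@H](Br)C2 | intermediate
28 | (2S,3S,6R,9R,10R)-2,10-dibromo-3-chloro-3,11,11-trimethyl-7-methylidenespiro[5.5]undecan-9-ol | C=C1C[C@@H](O)[C@H](Br)C(C)(C)[C@@]12CC[C@](C)(Cl)[C@@H](Br)C2 | intermediate
29 | (2S,3S,6R,10R)-2,10-dibromo-3-chloro-3,11,11-trimethyl-7-methylidenespiro[5.5]undecan-9-one | C=C1CC(=O)[C@H](Br)C(C)(C)[C@@]12CC[C@](C)(Cl)[C@@H](Br)C2 | intermediate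
30 | (2S,3S,6R,9S,10R)-2,10-dibromo-3-chloro-3,11,11-trimethyl-7-methylidenespiro[5.5]undecan-9-ol | C=C1C[C@H](O)[C@H](Br)C(C)(C)[C@@]12CC[C@](C)(Cl)[C@@H](Br)C2 | target

**Totals**

Total step count: 19.
Longest linear sequence: 17 (steps 3–19).

**Steps most likely to fail**

**Step 12 (carries the label).**
- What may go wrong:
  - The Lewis acid may ionise the allylic C7–O bond before the hindered aldehyde is attacked.
  - C8 may migrate in place of C11.
  - The chair with equatorial chlorine may compete and erode control at C6.
  - The dipole-minimised arrangement with the C2 oxygen anti to C3–Cl may erode face selectivity at C2.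
  - The two C7 epimers may not behave alike.
- Fallback, with known reactions only. The C1–C2 bond is made without acid and the shift is triggered separately.
  - From 20, vinylmagnesium bromide (THF, −78 °C, Cornforth-type addition, C2 epimers separated) gives the (2R,3S)-allylic alcohol F1.
  - Ring-closing metathesis (Hoveyda–Grubbs II, toluene, 80 °C) between the vinyl group and the 1,1-disubstituted alkene closes ring B as the cyclohexenol F2, in which the vinyl CH has become C1.
  - TBAF frees the tertiary carbinol to give the diol F3.
  - Cobalt-salen hydrogen-atom transfer with radical–polar crossover (Co(salen) cat., N-fluoro-2,4,6-collidinium triflate, PhSiH3, acetone) places hydrogen on C1 and raises the tertiary C6 radical to the cation level. This triggers the semipinacol ring enlargement and comes back to the route at 23.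
  - C6 would then rest on the ring B chair alone.

**Step 13.**
- What may go wrong:
  - Displacement may be slow, because the axial line of attack at C2 is flanked by fully substituted C3 and is syn-axial to C7.
  - The C7 carbonyl oxygen may participate at the rear of C2, leading to retention or to loss of a C8 proton.
  - The step depends on the C2 configuration delivered by step 12.
- Fallback: C2 and C3 are erased and both halogens are installed by addition, so material of either C2 configuration can be used.
  - From 23, 1,1'-thiocarbonyldiimidazole (DMAP, toluene, 80 °C) gives the C2 imidazolylthiocarbonate F4.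
  - Slow addition of Bu3SnH/AIBN in refluxing toluene generates the C2 radical, which expels the β-chlorine atom and gives the C2=C3 diene ketone F5.
  - One equivalent of Bu4NBrCl2 (CH2Cl2, −78 → 0 °C) adds BrCl to the more nucleophilic trisubstituted alkene.
  - With C11 held equatorial on ring B, Markovnikov attack of chloride at C3 and the Fürst–Plattner trans-diaxial rule are both met only by the bromonium ion on the face of C7. Bromine therefore ends axial on C2 and chlorine axial on C3, cis to C11, which comes back to the route at 24.

**Step 16.**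
- What may go wrong:
  - The bulky titanium carbene may fail to reach C7, which is shielded by C6/C11 and by the axial C2 bromine.
  - The aluminium by-product may ionise the tertiary chloride.
  - Low-valent titanium may cause reductive loss of the vicinal Br/Cl pair.
- Fallback: a small carbon nucleophile followed by elimination, in place of a metal carbene.
  - From 26, Me3SiCH2Li/CeCl3 (THF, −78 °C, cerium-modified Peterson addition) gives the β-hydroxysilane F6.
  - Aqueous HF in MeCN then brings about the Peterson elimination, which can only give the exocyclic alkene. It removes the C9 silyl group in the same operation and comes back to the route at 28.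

**Further compounds**

F1 | step 12 | (2R,3S)-allylic alcohol from vinyl addition to 20 (C7 epimer pair) | C=C[C@@H](O)[C@@](C)(Cl)CCC(=C)C1(O[Si](CC)(CC)CC)CC=CC1(C)C
F2 | step 12 | (2R,3S)-3-chloro-3-methyl-6-[2,2-dimethyl-1-(triethylsilyloxy)cyclopent-3-en-1-yl]cyclohex-1(6)-en-2-ol, route numbering | O[C@@H]1C=C(CC[C@]1(C)Cl)C1(O[Si](CC)(CC)CC)CC=CC1(C)C
F3 | step 12 | diol from desilylation of F2 | O[C@@H]1C=C(CC[C@]1(C)Cl)C1(O)CC=CC1(C)C
F4 | step 13 | C2 O-(imidazol-1-ylthiocarbonyl) derivative of 23 | O=C1CC=CC(C)(C)[C@@]12CC[C@](C)(Cl)[C@H](OC(=S)n3ccnc3)C2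
F5 | step 13 | (6S)-3,11,11-trimethylspiro[5.5]undeca-2,9-dien-7-one | O=C1CC=CC(C)(C)[C@@]12CCC(C)=CC2
F6 | step 16 | 7-hydroxy-7-(trimethylsilylmethyl) adduct of 26 (C7 open) | C[Si](C)(C)CC1(O)C[C@@H](O[Si](CC)(CC)CC)[C@H](Br)C(C)(C)[C@@]12CC[C@](C)(Cl)[C@@H](Br)C2
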